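## The problem

The target is a C2-symmetric dimer of two 3-methylquinolizidin-2-one units (ring A: N5, C6–C9, C9a; ring B: C1–C4, N5, C9a). The units are joined head to tail by two pentamethylene chains, each running from C9 of one unit to C1′ of the other. This closes a 16-membered carbocycle that contains C1, C9a and C9 of both halves and no heteroatom, so the macrocycle must be closed by C–C bond formation. Each half carries four stereocentres, (1R,3R,9S,9aS), eight in all. Three of them can be left to thermodynamic control: C1 and C3 flank the C2 ketone and epimerise by enolisation, and C9a lies on the N5–C9a bond of a β-amino ketone that opens and recloses by retro-aza-Michael/aza-Michael addition. C9 has no such pathway, so it must be set absolutely and it then governs the other three. The β-amino ketone does not tolerate strong acid with heat, because retro-Mannich cleavage of C1–C9a gives an N5=C9a iminium ion whose enamine would erase C9; the basic tertiary amine also binds Lewis acids and metal catalysts. The feature that makes the key step possible is that C9 is the ring-A carbon next to C9a. In a cyclic imine N5=C9a the C9–H bond is α to C=N and labile through the C9=C9a enamine, so a racemic precursor can drain through one enantiomer while hydride delivery sets C9a.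

## Retrosynthesis

**22 ⇒ 21 ⇒ 20.** No skeletal bond is cut; the C1–H and C1′–H bonds are removed to give bis(enone) 20. Base equilibration of the epimer mixture 21 is placed last because C1, C3 and C9a are all labile. 20 has two stereocentres fewer. The forward steps are an enone hydrogenation and an epimerisation that must leave C9 alone.

**20 ⇒ 18 ⇒ two molecules of 17.** Both C1–C(tether) bonds are cut by an aldol transform, which halves the molecule. A cut at C9 has no activating group to use, and a mid-chain alkene cut cannot distinguish head-to-tail from head-to-head pairing. A free keto aldehyde under base would let the aldehyde condense with itself, so the monomer 17 carries a C1=C2 silyl enol ether and the union is a Lewis-acid (Mukaiyama) aldol in which only C1 is nucleophilic. The forward reaction must dimerise 17 and then close the 16-membered ring in preference to chain growth.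

**17 ⇒ 16 ⇒ 15.** The formyl carbon is cut from the chain (hydroformylation transform) and the O–Si bond is cut. This is why the C9 side chain is carried as a but-3-enyl group: four tether carbons come from 3 and the fifth from the formyl group, so the alkene is a latent aldehyde that survives every earlier step. The forward steps need kinetic enolisation of ketone 15 at the C1 methylene, not the C3 methine, and a linear-selective hydroformylation that leaves the enol ether alone.

**15 ⇒ 12 + 13.** The N5–C4 and C3–C4 bonds are cut by a Mannich transform, so ring B comes from piperidine 12 and formaldehyde 13 after the dioxolane is removed (amino ketone 14). Only C3 can reach the N-methyleneiminium carbon in a six-membered transition state; attack through C1 would give a four-membered ring. The forward reaction is a one-flask ketal hydrolysis and 6-endo Mannich closure.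

**12 ⇒ 10 (key disconnection).** The N5–C9a bond and the C9a–H bond are cut by a reductive amination transform, which opens ring A to the acyclic, racemic δ-amino ketone 10. Its only stereocentre, C9, needs no control because the derived cyclic imine 11 racemises there. An auxiliary-based alkylation would set C9 but not C9a, and a chemical imine reduction could not choose between the imine enantiomers. The forward reaction asks one enzyme to accept one C9 epimer of 11 and to deliver hydride to one face of C9a.

**10 ⇒ 9 ⇒ 8.** The C6–N5 bond is traced to an azide displacement on chloride 8 followed by Staudinger reduction. These neutral conditions keep the dioxolane, which is what stops the C2 carbonyl from turning the imine into an enaminone.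

**8 ⇒ 7 ⇒ 5 + 6.** The C9–C8 bond is cut by alkylation with 1-bromo-3-chloropropane 6, with a phenylsulfonyl group as a temporary activator on C9. Direct alkylation of the unactivated ketone was rejected: it has two methylene α-positions (C9 and C1), and a C1 enolate can expel the β-ketal oxygen. In β-keto sulfone 5 only C9 is acidic enough for a carbonate base; the sulfonyl group is then removed reductively.

**5 ⇒ 2 + 4; 2 ⇒ 1; 4 ⇒ 3.** The C9a–C9 bond is cut by acylation of the α-sulfonyl carbanion of 4 with ester 2. Ester 2 is the dioxolane of ethyl 3-oxopentanoate 1, which already holds C1, C2, C3 and the C3 methyl in the right oxidation states. Sulfone 4 comes from 5-bromopent-1-ene 3.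

## Roads not taken

**Alternative 1:** Metathesis cyclodimerisation. The cut is through both tether C=C bonds next to C9 of the macrocyclic diene A2. The forward step is cross-metathesis followed by ring-closing metathesis of the ammonium salt of monomer A1 (C9 vinyl, C1 pent-4-enyl) with a second-generation Grubbs catalyst, then hydrogenation.
- Merits: metathesis is reversible, so the cyclic dimer can be reached under thermodynamic control. The hindered allylic vinyl group and the unhindered pentenyl group differ in reactivity, which biases head-to-tail pairing. Only hydrogenation and equilibration follow.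
- Weak points: A1 needs C9 as an allylic stereocentre bearing a vinyl group, with no built-in way to set it absolutely. Ruthenium hydride species can move that double bond into the ring and destroy the one centre that cannot be repaired. The C1 chain still has to be installed on the ketone.
- Comparison: in the macrocyclisation this road is better than the chosen plan, whose aldol closure is kinetic and irreversible. The chosen plan sets against it a catalytic, absolute solution for C9 in which C9 is never allylic.

**Alternative 2:** Rhodium [2+2+2] cycloaddition. The cut is through N5–C4, C3–C2, C2–C1 and N5–C9a of the bicyclic vinylogous amide A5. The forward step combines alkenyl isocyanate A3 with silylalkyne A4 under [Rh(C2H4)2Cl]2 and a TADDOL-derived phosphoramidite.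
- Merits: both rings and four bonds form in one step, with catalyst control at C9a.
- Weak points: C9 must already be present, enantiopure, in A3, next to the reacting alkene, where it can erode rate and selectivity. The catalyst-set centre C9a is the one that equilibrates anyway. Desilylation, reduction of the vinylogous amide, C1 functionalisation and the whole dimerisation remain.
- Comparison: for building the bicycle this road is shorter than the three steps used here (reduction, hydrolysis, Mannich). The chosen plan sets against it that its single asymmetric step is spent on C9, the centre that matters.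

**Alternative 3:** Imine allylboration cyclodimerisation. The cut is through both C9–C9a bonds of macrocycle A7. The forward step activates the allyltrifluoroborate of cyclic imine monomer A6 with BF3·OEt2; γ-addition to C9a of a second molecule, twice, closes the ring.
- Merits: this is the most convergent option, giving the macrocycle, both C9–C9a bonds and the C9/C9a relationship in one operation.
- Weak points: absolute control at C9 is relayed from C1 and C3 of A6, and C1 is α to the imine and itself labile. Cyclic aldimines self-condense. The oligomer problem is the same as here. Afterwards each vinyl group must still be homologated and closed onto N5 to make ring A, C1 must be inverted, and the ketals removed.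
- Comparison: more convergent in principle. The chosen plan sets against it direct enzyme control of C9 and a shorter sequence after the stereocentre is made.

Key step: step 8

Assumption: the configuration of 22 at C1, C3 and C9a (and C1′, C3′, C9a′) is taken to be the thermodynamic one for fixed (9S,9′S), because these centres epimerise by enolisation or retro-aza-Michael addition; step 15 relies on this.
Locants C1–C9a follow quinolizidine numbering in every intermediate; primes mark the second half.

## Route

Step 1
Reactants: 1 ethyl 3-oxopentanoate
Product: 2 ethyl 2-(2-ethyl-1,3-dioxolan-2-yl)acetate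
Conditions: HOCH2CH2OH (3 equiv), TsOH·H2O (cat.), toluene, reflux, Dean–Stark
Reagents that add atoms: ethane-1,2-diol, OCCO
Why: Acid-catalysed ketalisation of the ketone of a β-keto ester with azeotropic removal of water; the ester is untouched and C2 is masked for the whole first half of the route.

Step 2
Reactants: 3 5-bromopent-1-ene
Product: 4 (pent-4-en-1-ylsulfonyl)benzene
Conditions: PhSO2Na (1.2 equiv), n-Bu4NI (cat.), DMF, 60 °C
Reagents that add atoms: sodium benzenesulfinate, [Na+].[O-]S(=O)c1ccccc1
Why: SN2 S-alkylation of a sulfinate by a primary bromide gives the alkyl aryl sulfone.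

Step 3
Reactants: 2 ethyl 2-(2-ethyl-1,3-dioxolan-2-yl)acetate; 4 (pent-4-en-1-ylsulfonyl)benzene
Product: 5 1-(2-ethyl-1,3-dioxolan-2-yl)-3-(phenylsulfonyl)hept-6-en-2-one (racemic)
Conditions: 4 (2.2 equiv), n-BuLi (2.1 equiv), THF, −78 °C; then 2, −78 to 0 °C; aq. NH4Cl
Reagents that add atoms: none
Why: Claisen-type acylation of an α-sulfonyl carbanion by an ester forms the C9a–C9 bond; the second equivalent of carbanion deprotonates the β-keto sulfone as it forms, which prevents a second addition, and the excess of 4 is recovered.

Step 4
Reactants: 5 1-(2-ethyl-1,3-dioxolan-2-yl)-3-(phenylsulfonyl)hept-6-en-2-one; 6 1-bromo-3-chloropropane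
Product: 7 3-(3-chloropropyl)-1-(2-ethyl-1,3-dioxolan-2-yl)-3-(phenylsulfonyl)hept-6-en-2-one (racemic)
Conditions: 6 (3 equiv), Cs2CO3, NaI (cat.), DMF, 50 °C
Reagents that add atoms: none
Why: C-alkylation of the doubly activated C9 methine, the only position a carbonate base can deprotonate, so the regiochemistry is fixed; bromide is displaced in preference to chloride (SN2).

Step 5
Reactants: 7 3-(3-chloropropyl)-1-(2-ethyl-1,3-dioxolan-2-yl)-3-(phenylsulfonyl)hept-6-en-2-one
Product: 8 3-(3-chloropropyl)-1-(2-ethyl-1,3-dioxolan-2-yl)hept-6-en-2-one (racemic)
Conditions: SmI2 (2.5 equiv), THF–MeOH, −78 °C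
Reagents that add atoms: none
Why: Reductive desulfonylation of a β-keto sulfone by electron transfer gives a samarium enolate that MeOH protonates at C9; the alkyl chloride, alkene and dioxolane are inert at this temperature, and C9 is formed racemic on purpose.

Step 6
Reactants: 8 3-(3-chloropropyl)-1-(2-ethyl-1,3-dioxolan-2-yl)hept-6-en-2-one
Product: 9 3-(3-azidopropyl)-1-(2-ethyl-1,3-dioxolan-2-yl)hept-6-en-2-one (racemic)
Conditions: NaN3, NaI (cat.), DMF, 60 °C
Reagents that add atoms: sodium azide, [Na+].[N-]=[N+]=[N-]
Why: SN2 displacement of a primary chloride by azide under iodide catalysis.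

Step 7
Reactants: 9 3-(3-azidopropyl)-1-(2-ethyl-1,3-dioxolan-2-yl)hept-6-en-2-one
Product: 10 3-(3-aminopropyl)-1-(2-ethyl-1,3-dioxolan-2-yl)hept-6-en-2-one (racemic; in solution in equilibrium with its cyclic imine 11 and carried forward without storage)
Conditions: PPh3, THF, rt; then H2O, 50 °C
Reagents that add atoms: none
Why: Staudinger reduction of the azide under neutral conditions keeps the acid-labile dioxolane; hydrolysis of the iminophosphorane or its intramolecular aza-Wittig reaction leads to the same amine/imine pair.

Step 8
Reactants: 10 3-(3-aminopropyl)-1-(2-ethyl-1,3-dioxolan-2-yl)hept-6-en-2-one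
Product: 12 (2R,3S)-3-(but-3-en-1-yl)-2-[(2-ethyl-1,3-dioxolan-2-yl)methyl]piperidine, via cyclic imine 11 (not isolated)
Conditions: imine reductase (hit from a screened panel), NADP+ (cat.), D-glucose, glucose dehydrogenase, KH2PO4/K2HPO4 buffer pH 8.0, DMSO (5% v/v), 30 °C
Reagents that add atoms: none
Why: In buffer 10 closes by 6-exo-trig attack of N5 on the C9a ketone and loses water to give the tetrahydropyridine 11, so ring A exists before the enzyme acts. The C9–H bond of 11 is α to C=N and exchanges through the C9=C9a enamine, so the two enantiomers of 11 interconvert under the reaction conditions. The imine reductase binds one of them and transfers hydride from NADPH to one face of C9a, with NADPH regenerated by glucose dehydrogenase and glucose; the amine formed cannot epimerise, so the racemate is funnelled into one stereoisomer (dynamic kinetic resolution). The closest known reaction type is the imine-reductase reduction of 2-substituted and 2,3-disubstituted cyclic imines together with enzymatic dynamic kinetic resolution of α-branched imines. C9a is controlled by the enzyme's facial hydride delivery and C9 by the enzyme's choice between the equilibrating imine enantiomers, which together must give the trans (2R,3S) isomer. The step needs enantioselectivity, trans diastereoselectivity and racemisation faster than reduction; the dioxolane secures reactivity by preventing a C1=C9a enaminone, and C9 stays labile because it is the only stereogenic carbon α to the imine.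

Step 9
Reactants: 12 (2R,3S)-3-(but-3-en-1-yl)-2-[(2-ethyl-1,3-dioxolan-2-yl)methyl]piperidine; 13 formaldehyde
Product: 15 (3R,9S,9aR)-9-(but-3-en-1-yl)-3-methyloctahydro-2H-quinolizin-2-one, via free amino ketone 14 (not isolated)
Conditions: 1 M aq. HCl, THF, rt; then NaOAc to pH 4–5, 13 (37% aq., 1.1 equiv), 50 °C; aq. K2CO3 work-up
Reagents that add atoms: water, O
Why: Ketal hydrolysis followed by an intramolecular Mannich reaction: the N-methyleneiminium ion from N5 and 13 is attacked 6-endo by the C3 enol, the only enol carbon within reach, forming N5–C4 and C3–C4 and closing ring B. The C3 methyl settles equatorial (3R) by enolisation; C9 is untouched because the protonated amine cannot undergo retro-Mannich cleavage.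

Step 10
Reactants: 15 (3R,9S,9aR)-9-(but-3-en-1-yl)-3-methyloctahydro-2H-quinolizin-2-one
Product: 16 (3R,9S,9aS)-9-(but-3-en-1-yl)-2-[(tert-butyldimethylsilyl)oxy]-3-methyl-3,4,6,7,8,9-hexahydro-9aH-quinolizine
Conditions: LiN(i-Pr)2 (1.1 equiv), THF, −78 °C; then TBSCl, DMPU, −78 to 0 °C
Reagents that add atoms: tert-butyldimethylsilyl chloride, CC(C)(C)[Si](C)(C)Cl
Why: Kinetic deprotonation takes the C1 methylene rather than the C3 methine, as with 2-methylcyclohexanone and with bicyclic β-amino ketones, and O-silylation fixes the C1=C2 enol ether; at −78 °C the lithium enolate does not expel N5.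

Step 11
Reactants: 16 (3R,9S,9aS)-9-(but-3-en-1-yl)-2-[(tert-butyldimethylsilyl)oxy]-3-methyl-3,4,6,7,8,9-hexahydro-9aH-quinolizine
Product: 17 5-[(3R,9S,9aS)-2-[(tert-butyldimethylsilyl)oxy]-3-methyl-3,4,6,7,8,9-hexahydro-9aH-quinolizin-9-yl]pentanal
Conditions: Rh(acac)(CO)2 (1 mol%), Xantphos (2 mol%), CO/H2 (1:1, 10 bar), toluene, 70 °C
Reagents that add atoms: carbon monoxide, [C-]#[O+]
Why: Linear-selective hydroformylation of the terminal alkene with a wide-bite-angle diphosphine supplies the fifth tether carbon as the aldehyde; the trisubstituted silyl enol ether and the tertiary amine are inert, and without a Lewis acid the two ends of 17 do not react with each other.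

Step 12
Reactants: 17 5-[(3R,9S,9aS)-2-[(tert-butyldimethylsilyl)oxy]-3-methyl-3,4,6,7,8,9-hexahydro-9aH-quinolizin-9-yl]pentanal (two molecules)
Product: 18 macrocyclic bis(β-hydroxy ketone), the 16-membered head-to-tail cyclodimer in which C1 of each quinolizidin-2-one unit is bonded to the CH(OH) carbon ending the (CH2)4 chain from C9 of the other unit (mixture at C1, C1′ and both carbinol carbons)
Conditions: BF3·OEt2 (2.5 equiv per 17), CH2Cl2 (0.01 M), −78 to −40 °C; then aq. NaOH, MeOH, rt
Reagents that add atoms: none
Why: Mukaiyama aldol addition: the BF3-bound aldehyde is attacked by C1 of the enol silane, the only nucleophile present, while N5 is tied up as its boron adduct and the aldehyde cannot enolise. An intermolecular union is followed by closure of the linear dimer to the 16-membered ring; the intramolecular alternative within one monomer would be a strained bridged eight-membered ring. The new stereocentres form unselectively and are erased in steps 13–15.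

Step 13
Reactants: 18 macrocyclic bis(β-hydroxy ketone)
Product: 20 macrocyclic bis(enone) with exocyclic C1=CH and C1′=CH double bonds (E/Z mixture), via bis(mesylate) 19 (not isolated)
Conditions: MsCl, Et3N, CH2Cl2, 0 °C; then DBU, rt
Reagents that add atoms: none
Why: Mesylation of the aldol hydroxyls and E1cB elimination through the acidic C1–H give the conjugated exocyclic enones; this also removes the four stereocentres formed unselectively in step 12.

Step 14
Reactants: 20 macrocyclic bis(enone)
Product: 21 mixture of C1/C1′ epimers of the target (C3, C9 and C9a as in 22)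
Conditions: H2 (1 atm), Pd/C (10%), EtOAc, rt
Reagents that add atoms: none
Why: Heterogeneous hydrogenation of the trisubstituted enone C=C bonds leaves the ketones and amines untouched; C1 and C1′ form under kinetic control and are corrected in step 15.

Step 15
Reactants: 21 mixture of C1/C1′ epimers of the target
Product: 22 the target, (1R,3R,9S,9aS) in both halves
Conditions: K2CO3, MeOH, 40 °C
Reagents that add atoms: none
Why: Base-mediated equilibration: C1 and C3 epimerise by enolisation and C9a by reversible retro-aza-Michael opening of the N5–C9a bond, while C9 has no such pathway. Each half should settle into the trans-fused arrangement dictated by (9S): equatorial C9 chain and C3 methyl, and an axial C1 chain that avoids the syn-pentane clash with the C9 chain.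

## Compound list

1 | ethyl 3-oxopentanoate | CCC(=O)CC(=O)OCC | starting material
2 | ethyl 2-(2-ethyl-1,3-dioxolan-2-yl)acetate | CCC1(CC(=O)OCC)OCCO1 | intermediate
3 | 5-bromopent-1-ene | C=CCCCBr | starting material
4 | (pent-4-en-1-ylsulfonyl)benzene | C=CCCCS(=O)(=O)c1ccccc1 | intermediate
5 | 1-(2-ethyl-1,3-dioxolan-2-yl)-3-(phenylsulfonyl)hept-6-en-2-one (racemic) | CCC1(CC(=O)C(CCC=C)S(=O)(=O)c2ccccc2)OCCO1 | intermediate
6 | 1-bromo-3-chloropropane | ClCCCBr | starting material
7 | 3-(3-chloropropyl)-1-(2-ethyl-1,3-dioxolan-2-yl)-3-(phenylsulfonyl)hept-6-en-2-one (racemic) | CCC1(CC(=O)C(CCC=C)(CCCCl)S(=O)(=O)c2ccccc2)OCCO1 | intermediate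
8 | 3-(3-chloropropyl)-1-(2-ethyl-1,3-dioxolan-2-yl)hept-6-en-2-one (racemic) | CCC1(CC(=O)C(CCC=C)CCCCl)OCCO1 | intermediate
9 | 3-(3-azidopropyl)-1-(2-ethyl-1,3-dioxolan-2-yl)hept-6-en-2-one (racemic) | CCC1(CC(=O)C(CCC=C)CCCN=[N+]=[N-])OCCO1 | intermediate
10 | 3-(3-aminopropyl)-1-(2-ethyl-1,3-dioxolan-2-yl)hept-6-en-2-one (racemic) | CCC1(CC(=O)C(CCC=C)CCCN)OCCO1 | intermediate
11 | 5-(but-3-en-1-yl)-6-[(2-ethyl-1,3-dioxolan-2-yl)methyl]-2,3,4,5-tetrahydropyridine (racemic) | CCC1(CC2=NCCCC2CCC=C)OCCO1 | intermediate (not isolated)
12 | (2R,3S)-3-(but-3-en-1-yl)-2-[(2-ethyl-1,3-dioxolan-2-yl)methyl]piperidine | CCC1(OCCO1)C[C@H]2NCCC[C@@H]2CCC=C | intermediate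
13 | formaldehyde | C=O | starting material
14 | 1-[(2R,3S)-3-(but-3-en-1-yl)piperidin-2-yl]butan-2-one | CCC(=O)C[C@H]1NCCC[C@@H]1CCC=C | intermediate (not isolated)
15 | (3R,9S,9aR)-9-(but-3-en-1-yl)-3-methyloctahydro-2H-quinolizin-2-one | C[C@@H]1CN2CCC[C@H](CCC=C)[C@H]2CC1=O | intermediate
16 | (3R,9S,9aS)-9-(but-3-en-1-yl)-2-[(tert-butyldimethylsilyl)oxy]-3-methyl-3,4,6,7,8,9-hexahydro-9aH-quinolizine | C[C@@H]1CN2CCC[C@H](CCC=C)[C@H]2C=C1O[Si](C)(C)C(C)(C)C | intermediate
17 | 5-[(3R,9S,9aS)-2-[(tert-butyldimethylsilyl)oxy]-3-methyl-3,4,6,7,8,9-hexahydro-9aH-quinolizin-9-yl]pentanal | C[C@@H]1CN2CCC[C@H](CCCCC=O)[C@H]2C=C1O[Si](C)(C)C(C)(C)C | intermediate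
18 | macrocyclic bis(β-hydroxy ketone): 16-membered head-to-tail cyclodimer, C1 of each (3R,9S,9aS)-3-methylquinolizidin-2-one unit bonded to the CH(OH) carbon ending the (CH2)4 chain from C9 of the other unit; mixture at C1, C1′ and the carbinol carbons | C[C@@H]1CN2CCC[C@@H]3CCCCC(O)C4C(=O)[C@H](C)CN5CCC[C@H](CCCCC(O)C(C1=O)[C@H]32)[C@@H]45 | intermediate
19 | bis(methanesulfonate) of 18 | C[C@@H]1CN2CCC[C@@H]3CCCCC(OS(C)(=O)=O)C4C(=O)[C@H](C)CN5CCC[C@H](CCCCC(OS(C)(=O)=O)C(C1=O)[C@H]32)[C@@H]45 | intermediate (not isolated)
20 | macrocyclic bis(enone): as 18 with exocyclic C1=CH and C1′=CH double bonds in place of the aldol units (E/Z mixture) | C[C@@H]1CN2CCC[C@@H]3CCCCC=C4C(=O)[C@H](C)CN5CCC[C@H](CCCCC=C(C1=O)[C@H]32)[C@@H]45 | intermediate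
21 | C1/C1′ epimer mixture of the target (C3, C9, C9a as in 22; C1 and C1′ unassigned) | C[C@@H]1CN2CCC[C@@H]3CCCCCC4C(=O)[C@H](C)CN5CCC[C@H](CCCCCC(C1=O)[C@H]32)[C@@H]45 | intermediate
22 | target: C2-symmetric 16-membered dimer of 3-methylquinolizidin-2-one units joined C9→C1′ and C9′→C1 by pentamethylene chains, (1R,3R,9S,9aS) in both halves | C[C@@H]1CN2CCC[C@@H]3CCCCC[C@H]4C(=O)[C@H](C)CN5CCC[C@H](CCCCC[C@@H](C1=O)[C@H]32)[C@@H]45 | target

## Step count and least certain steps

Total step count: 15. Longest linear sequence: 14 steps (from 1 through steps 1 and 3–15; the same length from 3 through steps 2–15).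

**Step 8 (key step).** Racemisation of 11 through the enamine may be slower than reduction, so the reaction would run as a plain kinetic resolution and stall with the wrong imine enantiomer left over. The bulky C9a substituent may also be poorly accepted, or hydride delivery may favour the cis isomer; a wider enzyme panel, higher pH and higher temperature are the first adjustments. Fallback, setting out from 10/11: reduce with NaBH4 in MeOH to racemic 3-(but-3-en-1-yl)-2-[(2-ethyl-1,3-dioxolan-2-yl)methyl]piperidine F1 (cis/trans mixture). Take this through the conditions of step 9 to racemic 9-(but-3-en-1-yl)-3-methyloctahydro-2H-quinolizin-2-one F2, in which the β-amino ketone equilibrates C9a to the trans series. Resolve F2 by crystallisation of its salt with O,O′-di-p-toluoyltartaric acid, the acid's enantiomer chosen to give the (9S) ketone. The route is rejoined at 15.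

**Step 12.** Chain growth to linear oligomers may outrun closure of the 16-membered ring, because the C–C bond formation is irreversible. The Lewis acid may also be held by N5 and fail to activate the aldehyde. Fallback, setting out from 16 and 17: add 17 slowly to an excess of 16 and BF3·OEt2, so that the aldehyde of 17 meets only the enol silane of 16. This gives the linear mono-aldol, in which C1 of the butenyl-bearing ketone half is joined through CH(OH)(CH2)4 to C9 of a half that still carries its C1′=C2′ silyl enol ether, F3. Hydroformylation as in step 11 gives the seco aldehyde F4. BF3·OEt2 at high dilution then closes the ring in a purely intramolecular Mukaiyama aldol addition. The route is rejoined at 18.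

**Step 11.** Double-bond migration or branched aldehyde formation would shorten or branch the tether. Loss of the silyl enol ether, or a rhodium-promoted aldol reaction of the product at 70 °C, would consume the monomer. Fallback, setting out from 15, with the electrophile changed to an acetal:
- hydroformylate the ketone to 5-[(3R,9S,9aR)-3-methyl-2-oxooctahydro-2H-quinolizin-9-yl]pentanal F5;
- protect the aldehyde (CH(OMe)3, MeOH, camphorsulfonic acid) as (3R,9S,9aR)-9-(5,5-dimethoxypentyl)-3-methyloctahydro-2H-quinolizin-2-one F6;
- form the enol silane (LiN(i-Pr)2, TBSCl) to (3R,9S,9aS)-2-[(tert-butyldimethylsilyl)oxy]-9-(5,5-dimethoxypentyl)-3-methyl-3,4,6,7,8,9-hexahydro-9aH-quinolizine F7;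
- cyclodimerise with Me3SiOTf in a Mukaiyama-acetal reaction to the macrocyclic bis(β-methoxy ketone) F8;
- eliminate methanol with DBU.

The route is rejoined at 20.

**Step 4.** Alkylation at the hindered tertiary carbon may be slow, and O-alkylation of the enolate may compete. Fallback, setting out from 4, 6 and 2:
- alkylate lithiated 4 with 6 to [(1-chlorooct-7-en-4-yl)sulfonyl]benzene F9;
- reduce 2 with i-Bu2AlH at −78 °C to 2-(2-ethyl-1,3-dioxolan-2-yl)acetaldehyde F10;
- add lithiated F9 to F10 (Julia-type addition) to give 3-(3-chloropropyl)-1-(2-ethyl-1,3-dioxolan-2-yl)-3-(phenylsulfonyl)hept-6-en-2-ol F11;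
- oxidise (Dess–Martin oxidation).

The route is rejoined at 7.

**Step 15.** The solution equilibrium may not lie far enough on the side of 22, which would leave a mixture of C1/C3/C9a epimers. Prolonged heating could also open a retro-Mannich path that erodes C9. Fallback, setting out from 21: run the epimerisation as a crystallisation-induced diastereomer transformation, with catalytic DBU in a solvent from which the C2-symmetric 22 crystallises (for example MeCN, with seeding). The solid phase then drives the equilibrium, and no new compound is made on the way to 22.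

## Further compounds

F1 | step 8 | racemic 3-(but-3-en-1-yl)-2-[(2-ethyl-1,3-dioxolan-2-yl)methyl]piperidine (cis/trans mixture) | CCC1(OCCO1)CC2NCCCC2CCC=C
F2 | step 8 | racemic 9-(but-3-en-1-yl)-3-methyloctahydro-2H-quinolizin-2-one (relative configuration as in 15) | CC1CN2CCCC(CCC=C)C2CC1=O
F3 | step 12 | linear mono-aldol: (3R,9S,9aS)-9-(but-3-en-1-yl)-3-methylquinolizidin-2-one unit joined from C1 through CH(OH)(CH2)4 to C9 of a (3R,9S,9aS)-2-(tert-butyldimethylsilyloxy)-3-methyl-1,2-didehydroquinolizidine unit | C[C@@H]1CN2CCC[C@H](CCC=C)[C@H]2C(C1=O)C(O)CCCC[C@H]3CCCN4C[C@@H](C)C(O[Si](C)(C)C(C)(C)C)=C[C@H]34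
F4 | step 12 | seco aldehyde: as F3 with the but-3-enyl group replaced by 5-oxopentyl | C[C@@H]1CN2CCC[C@H](CCCCC=O)[C@H]2C(C1=O)C(O)CCCC[C@H]3CCCN4C[C@@H](C)C(O[Si](C)(C)C(C)(C)C)=C[C@H]34
F5 | step 11 | 5-[(3R,9S,9aR)-3-methyl-2-oxooctahydro-2H-quinolizin-9-yl]pentanal | C[C@@H]1CN2CCC[C@H](CCCCC=O)[C@H]2CC1=O
F6 | step 11 | (3R,9S,9aR)-9-(5,5-dimethoxypentyl)-3-methyloctahydro-2H-quinolizin-2-one | C[C@@H]1CN2CCC[C@H](CCCCC(OC)OC)[C@H]2CC1=O
F7 | step 11 | (3R,9S,9aS)-2-[(tert-butyldimethylsilyl)oxy]-9-(5,5-dimethoxypentyl)-3-methyl-3,4,6,7,8,9-hexahydro-9aH-quinolizine | C[C@@H]1CN2CCC[C@H](CCCCC(OC)OC)[C@H]2C=C1O[Si](C)(C)C(C)(C)C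
F8 | step 11 | macrocyclic bis(β-methoxy ketone): as 18 with OMe in place of both OH groups | C[C@@H]1CN2CCC[C@@H]3CCCCC(OC)C4C(=O)[C@H](C)CN5CCC[C@H](CCCCC(OC)C(C1=O)[C@H]32)[C@@H]45
F9 | step 4 | [(1-chlorooct-7-en-4-yl)sulfonyl]benzene (racemic) | ClCCCC(CCC=C)S(=O)(=O)c1ccccc1
F10 | step 4 | 2-(2-ethyl-1,3-dioxolan-2-yl)acetaldehyde | CCC1(CC=O)OCCO1
F11 | step 4 | 3-(3-chloropropyl)-1-(2-ethyl-1,3-dioxolan-2-yl)-3-(phenylsulfonyl)hept-6-en-2-ol (diastereomer mixture) | CCC1(CC(O)C(CCC=C)(CCCCl)S(=O)(=O)c2ccccc2)OCCO1
F0 | step 15 | none | none
A1 | alternative 1 | 9-ethenyl-3-methyl-1-(pent-4-en-1-yl)octahydro-2H-quinolizin-2-one, configured as in the target, as its p-toluenesulfonate salt | C[C@@H]1CN2CCC[C@H](C=C)[C@H]2[C@@H](CCCC=C)C1=O.Cc1ccc(cc1)S(=O)(=O)O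
A2 | alternative 1 | macrocyclic bis-quinolizidinone diene (tetradehydro target, E double bonds next to C9 and C9′) | C[C@@H]1CN2CCC[C@@H]3/C=C/CCC[C@H]4C(=O)[C@H](C)CN5CCC[C@H](/C=C/CCC[C@@H](C1=O)[C@H]32)[C@@H]45
A3 | alternative 2 | tert-butyl{[(6S)-6-ethenyl-9-isocyanatononyl]oxy}dimethylsilane | O=C=NCCC[C@H](CCCCCO[Si](C)(C)C(C)(C)C)C=C
A4 | alternative 2 | trimethyl(prop-1-yn-1-yl)silane | CC#C[Si](C)(C)C
A5 | alternative 2 | 9-[5-(tert-butyldimethylsilyloxy)pentyl]-3-methyl-4-(trimethylsilyl)-1,6,7,8,9,9a-hexahydro-2H-quinolizin-2-one | CC1=C([Si](C)(C)C)N2CCC[C@H](CCCCCO[Si](C)(C)C(C)(C)C)[C@H]2CC1=O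
A6 | alternative 3 | potassium salt of 10-methyl-1,4-dioxa-8-azaspiro[4.5]dec-7-ene carrying at C6 an (E)-8-(trifluoroborato)oct-6-en-1-yl chain | [K+].F[B-](F)(F)C/C=C/CCCCC[C@H]1C=NC[C@@H](C)C12OCCO2
A7 | alternative 3 | 16-membered carbocycle fused to two NH piperidine ethylene ketals, vinyl groups on C9 and C9′, C1 epimeric to the target | C=C[C@@H]3CCCCC[C@H]4[C@@H](NC[C@@H](C)C45OCCO5)[C@H](C=C)CCCCC[C@H]6[C@H]3NC[C@@H](C)C67OCCO7
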